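**Retrosynthetic overview**

1. The syn-(3R,5S)-diacetoxyheptane chain C1–C7 is recognised in a commercial cis-1,3-dioxane amine 1, which carries both stereocentres. Its nitrogen-bearing carbon becomes C1 and its ester carbon becomes C7; only this assignment gives the required enantiomer.
2. Key disconnection: the guaiacol ring carbon para to the phenol oxygen to chain C1. The bond is made by a nickel-catalysed reductive coupling of two electrophilic carbons: the C–Br carbon of aryl bromide 4 and C1 of pyridinium salt 3, which reacts through a C1 radical.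
3. Enabling feature: C1 is a primary CH2 whose nearest heteroatom is the C3 oxygen, so a C1 radical or alkylnickel can neither β-eliminate nor disturb C3 and C5, which are locked in the dioxane ring. The ring carbon to be joined has C–H on both sides and is an unhindered aryl bromide position.
4. Second disconnection: catechol ring carbon to C7, by the same like-polarity logic from primary bromide 7 (ester reduction, then bromination) and aryl bromide 8.
5. Rings: none is built. Both benzene rings and the temporary 1,3-dioxane arrive with 4, 8 and 1; the dioxane is opened in step 6, followed by diacetylation and debenzylation.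

Key step: step 2

Assumption: 1 (the acetonide-protected side-chain amine made on scale for atorvastatin), 2, 4 and 8 are taken as catalogue compounds.

**Route**

Step 1
Reactants: 1 tert-butyl 2-[(4R,6R)-6-(2-aminoethyl)-2,2-dimethyl-1,3-dioxan-4-yl]acetate; 2 2,4,6-triphenylpyrylium tetrafluoroborate
Product: 3 1-{2-[(4R,6R)-6-(2-tert-butoxy-2-oxoethyl)-2,2-dimethyl-1,3-dioxan-4-yl]ethyl}-2,4,6-triphenylpyridin-1-ium tetrafluoroborate
Conditions: EtOH, 4 Å MS, 70 °C; precipitation with Et2O
Reagents that add atoms: none
Why: The unhindered primary amine opens the pyrylium ring and recloses with loss of water only (pyrylium-to-pyridinium condensation), turning the C1–N bond into a redox-active leaving group under near-neutral conditions that the acetonide and tert-butyl ester should tolerate.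

Step 2
Reactants: 3 the pyridinium tetrafluoroborate; 4 1-(benzyloxy)-4-bromo-2-methoxybenzene
Product: 5 tert-butyl 2-[(4R,6R)-6-{2-[4-(benzyloxy)-3-methoxyphenyl]ethyl}-2,2-dimethyl-1,3-dioxan-4-yl]acetate
Conditions: NiBr2·glyme (10 mol %), 4,4'-dimethoxy-2,2'-bipyridine (12 mol %), Mn powder (2 equiv), MgCl2 (1 equiv), NMP, 60 °C
Reagents that add atoms: none
Why: Zerovalent nickel carrying the bipyridine ligand adds oxidatively to the C–Br bond of 4, while single-electron reduction of the pyridinium ring of 3 (by low-valent nickel or Mn) splits the C1–N bond into 2,4,6-triphenylpyridine and a primary C1 radical; the radical is captured by the arylnickel bromide, reductive elimination from trivalent nickel forms the aryl–CH2 bond, and Mn returns nickel to the zerovalent state. The closest known reaction type is the nickel-catalysed deaminative reductive cross-electrophile coupling of primary alkylpyridinium salts with aryl bromides, a union of two electrophilic carbons. No ring is closed and no stereocentre is formed; the two dioxane stereocentres lie two and four bonds from the radical and are not touched. The step needs cross-coupling over homo-coupling, which the partner pair secures because the two carbons are activated by different elementary steps (two-electron oxidative addition at the unhindered aryl bromide, one-electron fragmentation of the pyridinium). It also needs a C1 radical and alkylnickel that do not fragment, which holds because the nearest oxygen sits on C3, so neither β-scission nor β-elimination of an oxygen group is open. The tert-butyl ester, the acetonide and the benzyl ether should be inert to Mn and low-valent nickel under these neutral conditions.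

Step 3
Reactants: 5 the tert-butyl ester
Product: 6 2-[(4S,6R)-6-{2-[4-(benzyloxy)-3-methoxyphenyl]ethyl}-2,2-dimethyl-1,3-dioxan-4-yl]ethan-1-ol
Conditions: LiAlH4, THF, 0 °C to rt; aqueous NaOH work-up
Reagents that add atoms: none
Why: LiAlH4 reduction of an ester to the primary alcohol is reliable for tert-butyl esters, and the acetonide, the benzyl ether and both stereocentres are inert to hydride (the descriptor change at the dioxane carbon is only a priority change).

Step 4
Reactants: 6 the primary alcohol
Product: 7 (4R,6R)-4-{2-[4-(benzyloxy)-3-methoxyphenyl]ethyl}-6-(2-bromoethyl)-2,2-dimethyl-1,3-dioxane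
Conditions: CBr4, PPh3, CH2Cl2, 0 °C to rt
Reagents that add atoms: carbon tetrabromide, BrC(Br)(Br)Br
Why: The Appel reaction converts the unhindered primary alcohol into the bromide by SN2 displacement of an alkoxyphosphonium ion under near-neutral conditions that the acetonide tolerates, and no stereocentre is involved.

Step 5
Reactants: 7 the primary bromide; 8 1,2-bis(benzyloxy)-4-bromobenzene
Product: 9 (4R,6S)-4-{2-[4-(benzyloxy)-3-methoxyphenyl]ethyl}-6-{2-[3,4-bis(benzyloxy)phenyl]ethyl}-2,2-dimethyl-1,3-dioxane
Conditions: NiI2 hydrate (10 mol %), 4,4'-dimethoxy-2,2'-bipyridine (10 mol %), NaI (25 mol %), pyridine (10 mol %), Zn dust (2 equiv), DMPU, 60 °C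
Reagents that add atoms: none
Why: Nickel-catalysed reductive cross-electrophile coupling of a primary alkyl bromide with an aryl bromide (capture of the C7 radical by an arylnickel species, Zn as terminal reductant) forms the C7–aryl bond at a primary carbon whose nearest oxygen is on C5, so the stereocentres are not at risk.

Step 6
Reactants: 9 the bis-arylated acetonide
Product: 10 (3R,5S)-1-[4-(benzyloxy)-3-methoxyphenyl]-7-[3,4-bis(benzyloxy)phenyl]heptane-3,5-diol
Conditions: 1 M aq HCl, THF, rt
Reagents that add atoms: none
Why: Acid-catalysed hydrolysis of the isopropylidene acetal frees the syn-1,3-diol without breaking a C–O bond at either stereocentre, and benzyl aryl ethers are stable to dilute aqueous acid.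

Step 7
Reactants: 10 the syn-diol
Product: 11 (3R,5S)-1-[4-(benzyloxy)-3-methoxyphenyl]-7-[3,4-bis(benzyloxy)phenyl]heptane-3,5-diyl diacetate
Conditions: Ac2O, pyridine, DMAP (cat.), CH2Cl2, rt
Reagents that add atoms: acetic anhydride, CC(=O)OC(C)=O
Why: DMAP-catalysed acylation of both secondary alcohols with acetic anhydride proceeds with retention because only O–H bonds are broken.

Step 8
Reactants: 11 the tribenzyl diacetate
Product: 12 (3R,5S)-7-(3,4-dihydroxyphenyl)-1-(4-hydroxy-3-methoxyphenyl)heptane-3,5-diyl diacetate (C3 is the acetoxy carbon on the guaiacol side)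
Conditions: H2 (1 atm), 10% Pd/C, EtOAc–MeOH, rt
Reagents that add atoms: none
Why: Palladium-catalysed hydrogenolysis cleaves the three benzyl aryl ethers to toluene and the free phenols, while the alkyl acetates, the aryl methyl ether and the stereocentres should be unaffected under neutral conditions.

**Compound list**

1 | tert-butyl 2-[(4R,6R)-6-(2-aminoethyl)-2,2-dimethyl-1,3-dioxan-4-yl]acetate (cis-dioxane) | NCC[C@@H]1C[C@H](CC(=O)OC(C)(C)C)OC(C)(C)O1 | starting material
2 | 2,4,6-triphenylpyrylium tetrafluoroborate | c1ccc(cc1)-c1cc(-c2ccccc2)cc(-c2ccccc2)[o+]1.F[B-](F)(F)F | starting material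
3 | 1-{2-[(4R,6R)-6-(2-tert-butoxy-2-oxoethyl)-2,2-dimethyl-1,3-dioxan-4-yl]ethyl}-2,4,6-triphenylpyridin-1-ium tetrafluoroborate | c1ccc(cc1)-c2cc(-c3ccccc3)cc(-c4ccccc4)[n+]2CC[C@@H]5C[C@H](CC(=O)OC(C)(C)C)OC(C)(C)O5.F[B-](F)(F)F | intermediate
4 | 1-(benzyloxy)-4-bromo-2-methoxybenzene | COc1cc(Br)ccc1OCc1ccccc1 | starting material
5 | tert-butyl 2-[(4R,6R)-6-{2-[4-(benzyloxy)-3-methoxyphenyl]ethyl}-2,2-dimethyl-1,3-dioxan-4-yl]acetate | COc1cc(CC[C@@H]2C[C@H](CC(=O)OC(C)(C)C)OC(C)(C)O2)ccc1OCc1ccccc1 | intermediate
6 | 2-[(4S,6R)-6-{2-[4-(benzyloxy)-3-methoxyphenyl]ethyl}-2,2-dimethyl-1,3-dioxan-4-yl]ethan-1-ol | COc1cc(CC[C@@H]2C[C@H](CCO)OC(C)(C)O2)ccc1OCc1ccccc1 | intermediate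
7 | (4R,6R)-4-{2-[4-(benzyloxy)-3-methoxyphenyl]ethyl}-6-(2-bromoethyl)-2,2-dimethyl-1,3-dioxane | COc1cc(CC[C@@H]2C[C@H](CCBr)OC(C)(C)O2)ccc1OCc1ccccc1 | intermediate
8 | 1,2-bis(benzyloxy)-4-bromobenzene | Brc1ccc(OCc2ccccc2)c(OCc2ccccc2)c1 | starting material
9 | (4R,6S)-4-{2-[4-(benzyloxy)-3-methoxyphenyl]ethyl}-6-{2-[3,4-bis(benzyloxy)phenyl]ethyl}-2,2-dimethyl-1,3-dioxane | COc1cc(CC[C@@H]2C[C@H](CCc3ccc(OCc4ccccc4)c(OCc4ccccc4)c3)OC(C)(C)O2)ccc1OCc1ccccc1 | intermediate
10 | (3R,5S)-1-[4-(benzyloxy)-3-methoxyphenyl]-7-[3,4-bis(benzyloxy)phenyl]heptane-3,5-diol | COc1cc(CC[C@@H](O)C[C@@H](O)CCc2ccc(OCc3ccccc3)c(OCc3ccccc3)c2)ccc1OCc1ccccc1 | intermediate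
11 | (3R,5S)-1-[4-(benzyloxy)-3-methoxyphenyl]-7-[3,4-bis(benzyloxy)phenyl]heptane-3,5-diyl diacetate | COc1cc(CC[C@@H](OC(C)=O)C[C@@H](OC(C)=O)CCc2ccc(OCc3ccccc3)c(OCc3ccccc3)c2)ccc1OCc1ccccc1 | intermediate
12 | (3R,5S)-7-(3,4-dihydroxyphenyl)-1-(4-hydroxy-3-methoxyphenyl)heptane-3,5-diyl diacetate | COc1cc(CC[C@H](C[C@H](CCc2ccc(O)c(O)c2)OC(C)=O)OC(C)=O)ccc1O | target

**Totals**

Total step count: 8. Longest linear sequence: 8 steps (1 to 12).

**Steps most likely to fail**

Step 2. Oxidative addition of the electron-rich aryl bromide may lag behind radical generation, so the C1 radical could be lost to reduction or dimerisation. The fallback separates the two events. It sets out from 3: photochemical deaminative borylation (bis(catecholato)diboron, DMA, blue light; then pinacol, Et3N) should give tert-butyl 2-[(4R,6R)-2,2-dimethyl-6-[2-(4,4,5,5-tetramethyl-1,3,2-dioxaborolan-2-yl)ethyl]-1,3-dioxan-4-yl]acetate F1. A Suzuki–Miyaura coupling of this primary alkylboronate with 4 (Pd(OAc)2, RuPhos, K2CO3, toluene–H2O, 80 °C) then makes the same aryl–C1 bond by a two-electron palladium cycle and returns to the route at 5.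

Step 5. Homocoupling of the alkyl bromide, β-hydride elimination or hydrodehalogenation may outrun cross-coupling with the electron-rich, doubly oxygenated aryl bromide. The fallback replaces the reductive coupling by a nucleophile–electrophile coupling. It sets out from 7: zinc insertion (Zn dust, LiCl, THF, 50 °C) should give bromo{2-[(4R,6R)-6-{2-[4-(benzyloxy)-3-methoxyphenyl]ethyl}-2,2-dimethyl-1,3-dioxan-4-yl]ethyl}zinc F2, used without isolation. Negishi coupling with 8 (Pd(OAc)2, SPhos, THF, rt to 50 °C) returns to the route at 9.

Step 8. The palladium surface may be poisoned by traces of halide, zinc or nickel carried from steps 4 and 5, stalling at partly benzylated material, and the freed catechol may be air-oxidised on long exposure. The fallback sets out from 11 and cleaves the benzyl ethers by Lewis acid instead: BCl3 with pentamethylbenzene as cation scavenger, CH2Cl2, −78 °C, methanol quench. This should leave the alkyl acetates and the aryl methyl ether intact and returns directly to 12; it makes no new compound (entry F0).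

Further compounds
F1 | step 2 | tert-butyl 2-[(4R,6R)-2,2-dimethyl-6-[2-(4,4,5,5-tetramethyl-1,3,2-dioxaborolan-2-yl)ethyl]-1,3-dioxan-4-yl]acetate | CC1(C)OB(CC[C@@H]2C[C@H](CC(=O)OC(C)(C)C)OC(C)(C)O2)OC1(C)C
F2 | step 5 | bromo{2-[(4R,6R)-6-{2-[4-(benzyloxy)-3-methoxyphenyl]ethyl}-2,2-dimethyl-1,3-dioxan-4-yl]ethyl}zinc | COc1cc(CC[C@@H]2C[C@H](CC[Zn]Br)OC(C)(C)O2)ccc1OCc1ccccc1
F0 | step 8 | none | none
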